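The route rests on cutting both C–O bonds of the 1,4-dioxane ring (O1–C2 and O4–C3, benzodioxine numbering). The complete (1S)-1-aryl-2-isopropylideneindane is carried as a free catechol, and the C5 unit as an enantiopure epoxy nosylate. In one operation the open, more acidic O4–H displaces the primary sulfonate. O1, shielded by the indanyl group on C8, then opens the trisubstituted epoxide 6-exo at its CH carbon with inversion. This closes the last ring, sets C2 and unveils the tertiary carbinol. The step exploits the vicinal O1–C2(H)/C(CH3)2–OH pair, the retron of an epoxide opening, and the unequal surroundings of O1 and O4 on the arene.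

Key step: step 11

Assumption: the (S,S)-bis(oxazoline) is taken to give (1S)-15, otherwise its antipode is used; indane positions are numbered as in the target throughout (C1 carries the aryl group, C7 the formyl carbon).

Step 1
Reactants: 1 1,2,6,7-tetrahydro-8H-indeno[5,4-b]furan-8-one
Product: 2 6,7-dihydro-8H-indeno[5,4-b]furan-8-one
Conditions: DDQ, 1,4-dioxane, reflux
Reagents that add atoms: none
Why: DDQ dehydrogenation (hydride abstraction at the benzylic CH2 of the dihydrofuran, then proton loss) should aromatize the oxygen ring to a benzofuran, whose C2=C3 bond is the latent formyl/hydroxyl pair already placed at C7/C6.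

Step 2
Reactants: 2 6,7-dihydro-8H-indeno[5,4-b]furan-8-one
Product: 4 6-hydroxy-1-oxoindane-7-carbaldehyde, via keto aldehyde formate 3 (not isolated)
Conditions: O3, CH2Cl2, −78 °C; Me2S; then MeOH, K2CO3 (cat.), 0 °C
Reagents that add atoms: ozone, [O-][O+]=O
Why: Ozonolysis (Criegee mechanism) should cleave only the enol-ether-like furan C2=C3 bond, giving the C7 aldehyde and the C6 aryl formate, and the formate is removed by mild methanolysis.

Step 3
Reactants: 4 6-hydroxy-1-oxoindane-7-carbaldehyde
Product: 5 6-(methoxymethoxy)-1-oxoindane-7-carbaldehyde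
Conditions: NaH, DMF, 0 °C; MOMCl
Reagents that add atoms: chloromethyl methyl ether (MOMCl), COCCl
Why: Williamson-type O-alkylation works because one equivalent of NaH ionizes only the acidic chelated phenol and the phenoxide is trapped by the reactive chloromethyl ether.

Step 4
Reactants: 5 6-(methoxymethoxy)-1-oxoindane-7-carbaldehyde
Product: 6 7-(dimethoxymethyl)-6-(methoxymethoxy)indan-1-one
Conditions: HC(OMe)3, MeOH, camphorsulfonic acid (cat.), rt
Reagents that add atoms: trimethyl orthoformate, COC(OC)OC
Why: Acid-catalysed acetalization with an orthoester as water scavenger should mask the aldehyde selectively, because the conjugated aryl ketone is far less electrophilic and the MOM ether tolerates a trace of mild acid.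

Step 5
Reactants: 6 7-(dimethoxymethyl)-6-(methoxymethoxy)indan-1-one
Product: 8 7-(dimethoxymethyl)-6-(methoxymethoxy)-2-(propan-2-ylidene)indan-1-one, via aldol adduct 7 (not isolated)
Conditions: KOH (cat.), acetone (solvent)/MeOH, reflux
Reagents that add atoms: acetone, CC(C)=O
Why: In this crossed aldol condensation (Claisen–Schmidt type) the indanone enolate adds to the large excess of acetone, and E1cB loss of water from 7 is driven by conjugation with the aryl ketone, which places the tetrasubstituted alkene unambiguously at C2.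

Step 6
Reactants: 8 7-(dimethoxymethyl)-6-(methoxymethoxy)-2-(propan-2-ylidene)indan-1-one
Product: 9 rac-7-(dimethoxymethyl)-6-(methoxymethoxy)-2-(propan-2-ylidene)indan-1-ol
Conditions: NaBH4, CeCl3·7H2O, MeOH, 0 °C
Reagents that add atoms: none
Why: Luche reduction should attack the enone in the 1,2 sense only, so the alkene stays, and the racemic carbinol centre is harmless because step 8 is stereoconvergent.

Step 7
Reactants: 10 4-methylcatechol
Product: 11 5-methyl-2,2-diphenyl-1,3-benzodioxole
Conditions: Ph2CCl2, neat, 170 °C
Reagents that add atoms: dichlorodiphenylmethane, ClC(Cl)(c1ccccc1)c1ccccc1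
Why: Ketalization of a catechol with a gem-dichloride (double O-alkylation through the stabilised diarylchloromethyl cation) ties both oxygens back in one hydrogenolysable group that also directs ortho-lithiation.

Step 8
Reactants: 9 rac-7-(dimethoxymethyl)-6-(methoxymethoxy)-2-(propan-2-ylidene)indan-1-ol; 11 5-methyl-2,2-diphenyl-1,3-benzodioxole
Product: 15 4-[(1S)-7-(dimethoxymethyl)-6-(methoxymethoxy)-2-(propan-2-ylidene)indan-1-yl]-6-methyl-2,2-diphenyl-1,3-benzodioxole, via aryllithium 12 (not isolated), via arylzinc iodide 13 (not isolated), via allylic mesylate 14 (not isolated)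
Conditions: 11, n-BuLi, THF, 0 °C, then ZnI2; separately 9, MsCl, Et3N, CH2Cl2/THF, −45 °C; combine with NiBr2·diglyme (10 mol %), (4S,4'S)-2,2'-(propane-2,2-diyl)bis(4-phenyl-4,5-dihydrooxazole) (13 mol %), LiI, −45 °C
Reagents that add atoms: none
Why: Directed ortho-lithiation occurs at the ring position next to the oxygen para to methyl and away from the methyl group; the stereoconvergent nickel-catalysed Negishi arylation of the racemic secondary benzylic (here also allylic) mesylate then passes through a planar benzylic/allylic radical, so both enantiomers of 9 converge, the chiral bis(oxazoline)–arylnickel complex sets (1S), and the C–C bond should form at the secondary terminus C1 rather than at the fully substituted CMe2 terminus, which keeps the alkene in place.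

Step 9
Reactants: 15 4-[(1S)-7-(dimethoxymethyl)-6-(methoxymethoxy)-2-(propan-2-ylidene)indan-1-yl]-6-methyl-2,2-diphenyl-1,3-benzodioxole
Product: 16 3-[(1S)-7-(dimethoxymethyl)-6-(methoxymethoxy)-2-(propan-2-ylidene)indan-1-yl]-5-methylbenzene-1,2-diol
Conditions: H2 (1 atm), Pd/C, THF/MeOH, rt
Reagents that add atoms: none
Why: Catalytic hydrogenolysis of the doubly benzylic ketal C–O bonds should free the catechol under neutral conditions that spare the MOM ether, the dimethyl acetal and the hindered tetrasubstituted alkene, and that avoid acid while O1–H sits next to that alkene.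

Step 10
Reactants: 17 3-methylbut-2-en-1-ol (prenol)
Product: 19 [(2R)-3,3-dimethyloxiran-2-yl]methyl 3-nitrobenzenesulfonate, via epoxy alcohol 18 (not isolated)
Conditions: Ti(OiPr)4 (cat.), D-(−)-diisopropyl tartrate (cat.), t-BuOOH, 4 Å molecular sieves, CH2Cl2, −20 °C; then Et3N, DMAP (cat.), 3-nitrobenzenesulfonyl chloride, −20 to 0 °C
Reagents that add atoms: tert-butyl hydroperoxide, CC(C)(C)OO; 3-nitrobenzenesulfonyl chloride, O=S(=O)(Cl)c1cccc([N+](=O)[O-])c1
Why: In the Katsuki–Sharpless asymmetric epoxidation the titanium/D-(−)-tartrate complex delivers oxygen to the alkene face that gives the (2R)-epoxide, and sulfonylation in the same flask avoids isolating the volatile, water-soluble epoxy alcohol.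

Step 11
Reactants: 16 3-[(1S)-7-(dimethoxymethyl)-6-(methoxymethoxy)-2-(propan-2-ylidene)indan-1-yl]-5-methylbenzene-1,2-diol; 19 [(2R)-3,3-dimethyloxiran-2-yl]methyl 3-nitrobenzenesulfonate
Product: 21 2-{(2S)-8-[(1S)-7-(dimethoxymethyl)-6-(methoxymethoxy)-2-(propan-2-ylidene)indan-1-yl]-6-methyl-2,3-dihydro-1,4-benzodioxin-2-yl}propan-2-ol, via glycidyl ether 20 (not isolated)
Conditions: Cs2CO3, degassed DMF, argon, rt then 60 °C
Reagents that add atoms: none
Why: Cs2CO3 first ionizes the more acidic and unhindered O4–H (meta to the aryl methyl, flanked by H-5), whose phenoxide displaces the primary nosylate of 19 by SN2 without touching the epoxide carbon to give 20, after which the neighbouring O1 phenoxide opens the trisubstituted epoxide at its CH carbon and proton transfer leaves the tertiary carbinol. The closest known reaction type is the annulation of catechols with glycidyl sulfonates to 2-(hydroxymethyl)-1,4-benzodioxanes, that is a Williamson etherification followed by an intramolecular epoxide opening. The dioxane ring closes in the 6-exo-tet mode, since the 7-endo alternative would need SN2 attack at the fully substituted CMe2 carbon and is shut off under basic conditions. The new stereocentre C2 is controlled by the (2R)-epoxide set in step 10: backside attack inverts it to (2S), and because the gem-dimethyl terminus blocks attack at the distal epoxide carbon, no Payne-type or epoxide-first pathway can scramble it. The step needs O4-before-O1 site selectivity, secured by the bulky indan-1-yl group ortho to O1 and by the lower acidity of O1–H (para to methyl), and chemoselectivity over the third phenol and the aldehyde, secured by the MOM ether and the dimethyl acetal. C1 is left untouched because neither acid nor strong base is present.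

Step 12
Reactants: 21 2-{(2S)-8-[(1S)-7-(dimethoxymethyl)-6-(methoxymethoxy)-2-(propan-2-ylidene)indan-1-yl]-6-methyl-2,3-dihydro-1,4-benzodioxin-2-yl}propan-2-ol
Product: 22 diaporindene H
Conditions: HCl (1 M aq), THF, rt
Reagents that add atoms: water, O
Why: Acid-catalysed acetal hydrolysis should remove the dimethyl acetal and the MOM ether together; with O1 now locked in the dioxane no chroman can form from the alkene, and neither stereocentre is ionisable under these mild conditions.

Compound list
1 | 1,2,6,7-tetrahydro-8H-indeno[5,4-b]furan-8-one | O=C1CCc2ccc3OCCc3c21 | starting material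
2 | 6,7-dihydro-8H-indeno[5,4-b]furan-8-one | O=C1CCc2ccc3occc3c21 | intermediate
3 | 7-formyl-1-oxoindan-6-yl formate | O=COc1ccc2CCC(=O)c2c1C=O | intermediate
4 | 6-hydroxy-1-oxoindane-7-carbaldehyde | O=Cc1c(O)ccc2CCC(=O)c12 | intermediate
5 | 6-(methoxymethoxy)-1-oxoindane-7-carbaldehyde | O=Cc1c(OCOC)ccc2CCC(=O)c12 | intermediate
6 | 7-(dimethoxymethyl)-6-(methoxymethoxy)indan-1-one | COC(OC)c1c(OCOC)ccc2CCC(=O)c12 | intermediate
7 | rac-7-(dimethoxymethyl)-2-(2-hydroxypropan-2-yl)-6-(methoxymethoxy)indan-1-one | COC(OC)c1c(OCOC)ccc2CC(C(C)(C)O)C(=O)c12 | intermediate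
8 | 7-(dimethoxymethyl)-6-(methoxymethoxy)-2-(propan-2-ylidene)indan-1-one | COC(OC)c1c(OCOC)ccc2CC(=C(C)C)C(=O)c12 | intermediate
9 | rac-7-(dimethoxymethyl)-6-(methoxymethoxy)-2-(propan-2-ylidene)indan-1-ol | COC(OC)c1c(OCOC)ccc2CC(=C(C)C)C(O)c12 | intermediate
10 | 4-methylcatechol (4-methylbenzene-1,2-diol) | Cc1ccc(O)c(O)c1 | starting material
11 | 5-methyl-2,2-diphenyl-1,3-benzodioxole | Cc1ccc2OC(c3ccccc3)(c3ccccc3)Oc2c1 | intermediate
12 | (6-methyl-2,2-diphenyl-1,3-benzodioxol-4-yl)lithium | [Li]c1cc(C)cc2OC(c3ccccc3)(c3ccccc3)Oc12 | intermediate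
13 | (6-methyl-2,2-diphenyl-1,3-benzodioxol-4-yl)zinc iodide | I[Zn]c1cc(C)cc2OC(c3ccccc3)(c3ccccc3)Oc12 | intermediate
14 | rac-7-(dimethoxymethyl)-6-(methoxymethoxy)-2-(propan-2-ylidene)indan-1-yl methanesulfonate | COC(OC)c1c(OCOC)ccc2CC(=C(C)C)C(OS(C)(=O)=O)c12 | intermediate
15 | 4-[(1S)-7-(dimethoxymethyl)-6-(methoxymethoxy)-2-(propan-2-ylidene)indan-1-yl]-6-methyl-2,2-diphenyl-1,3-benzodioxole | CC(C)=C1Cc2ccc(OCOC)c(C(OC)OC)c2[C@H]1c1cc(C)cc2c1OC(c1ccccc1)(c1ccccc1)O2 | intermediate
16 | 3-[(1S)-7-(dimethoxymethyl)-6-(methoxymethoxy)-2-(propan-2-ylidene)indan-1-yl]-5-methylbenzene-1,2-diol | CC(C)=C1Cc2ccc(OCOC)c(C(OC)OC)c2[C@H]1c1cc(C)cc(O)c1O | intermediate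
17 | 3-methylbut-2-en-1-ol (prenol) | CC(C)=CCO | starting material
18 | [(2R)-3,3-dimethyloxiran-2-yl]methanol | OC[C@H]1OC1(C)C | intermediate
19 | [(2R)-3,3-dimethyloxiran-2-yl]methyl 3-nitrobenzenesulfonate | O=S(=O)(OC[C@H]1OC1(C)C)c1cccc([N+](=O)[O-])c1 | intermediate
20 | 2-[(1S)-7-(dimethoxymethyl)-6-(methoxymethoxy)-2-(propan-2-ylidene)indan-1-yl]-6-{[(2R)-3,3-dimethyloxiran-2-yl]methoxy}-4-methylphenol | CC(C)=C1Cc2ccc(OCOC)c(C(OC)OC)c2[C@H]1c1cc(C)cc(OC[C@H]2OC2(C)C)c1O | intermediate
21 | 2-{(2S)-8-[(1S)-7-(dimethoxymethyl)-6-(methoxymethoxy)-2-(propan-2-ylidene)indan-1-yl]-6-methyl-2,3-dihydro-1,4-benzodioxin-2-yl}propan-2-ol | CC(C)=C1Cc2ccc(OCOC)c(C(OC)OC)c2[C@H]1c1cc(C)cc2c1O[C@H](C(C)(C)O)CO2 | intermediate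
22 | diaporindene H, (1S)-6-hydroxy-1-[(3S)-3-(2-hydroxypropan-2-yl)-7-methyl-2,3-dihydro-1,4-benzodioxin-5-yl]-2-(propan-2-ylidene)indane-7-carbaldehyde | CC(C)=C1Cc2ccc(O)c(C=O)c2[C@H]1c1cc(C)cc2c1O[C@H](C(C)(C)O)CO2 | target

Total step count: 12. Longest linear sequence: 10 steps (1, 2, 3, 4, 5, 6, 8, 9, 11, 12).

Steps most likely to fail

Step 8. Radical capture and reductive elimination at C1 may be slow, because C1 is flanked by the C7 acetal and the isopropylidene group. Part of the C–C bond formation may leak to the CMe2 terminus, and the ortho-oxygenated arylzinc may be discriminated poorly by the chiral nickel complex. The fallback changes both the bond-forming mechanism and the source of stereocontrol.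
- Setting out from 9, a Re2O7-catalysed 1,3-transposition of the allylic alcohol gives the conjugated tertiary allylic alcohol 2-[4-(dimethoxymethyl)-5-(methoxymethoxy)-1H-inden-2-yl]propan-2-ol F1.
- This is acetylated (Ac2O, Et3N, DMAP) to the tertiary allylic acetate F2.
- The lithium diarylcuprate F3, made from aryllithium 12 and CuI, displaces the acetate in the anti-SN2' sense. This is regiospecific for C1, regenerates the isopropylidene group, and gives the racemic coupling product F4.
- Hydrogenolysis under the conditions of step 9 gives the racemic catechol F5.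
- The annulation of step 11 with enantiopure 19 turns the two enantiomers into 21 and its (1R)-epimer F6, which are separated by chromatography or crystallisation.
- The route is rejoined at 21.

Step 11. The first alkylation may take place on O1, which would give the constitutional isomer with the carbinol-bearing carbon on O4. Both oxygens may be alkylated, and the catecholate may be oxidised by traces of air. The fallback sets out from 16 and replaces phenoxide alkylation by activation of the alcohol under neutral conditions.
- Mitsunobu etherification (PPh3, DIAD, THF, 0 °C) uses the isolated epoxy alcohol 18. The betaine deprotonates the more acidic O4–H, and the bulky alkoxyphosphonium ion is approached by the open oxygen.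
- The glycidyl ether 20 is then isolated and freed from any O1-ether.
- The ring is closed in a separate operation (K2CO3, MeOH, rt) to come back at 21.
- This fallback makes no compound outside the list (F0).

Step 5. The ketone–ketone aldol equilibrium may lie on the side of the reactants, and self-condensation of acetone may outrun the crossed reaction. The fallback sets out from 6 and replaces the thermodynamic condensation by a kinetic, stepwise sequence.
- The lithium enolate (LiN(iPr)2, THF, −78 °C) is quenched with acetone, and the aldol adduct 7 is isolated.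
- Its tertiary hydroxyl is activated as the tertiary mesylate F7 (MsCl, Et3N, CH2Cl2, 0 °C).
- DBU induces E1cB elimination towards the carbonyl group, coming back at 8.

Further compounds
F1 | step 8 | 2-[4-(dimethoxymethyl)-5-(methoxymethoxy)-1H-inden-2-yl]propan-2-ol | COC(OC)c1c(OCOC)ccc2CC(C(C)(C)O)=Cc12
F2 | step 8 | 2-[4-(dimethoxymethyl)-5-(methoxymethoxy)-1H-inden-2-yl]propan-2-yl acetate | COC(OC)c1c(OCOC)ccc2CC(C(C)(C)OC(C)=O)=Cc12
F3 | step 8 | lithium bis(6-methyl-2,2-diphenyl-1,3-benzodioxol-4-yl)cuprate | [Li+].Cc1cc([Cu-]c2cc(C)cc3OC(c4ccccc4)(c4ccccc4)Oc23)c2OC(c3ccccc3)(c3ccccc3)Oc2c1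
F4 | step 8 | rac-4-[7-(dimethoxymethyl)-6-(methoxymethoxy)-2-(propan-2-ylidene)indan-1-yl]-6-methyl-2,2-diphenyl-1,3-benzodioxole | CC(C)=C1Cc2ccc(OCOC)c(C(OC)OC)c2C1c1cc(C)cc2c1OC(c1ccccc1)(c1ccccc1)O2
F5 | step 8 | rac-3-[7-(dimethoxymethyl)-6-(methoxymethoxy)-2-(propan-2-ylidene)indan-1-yl]-5-methylbenzene-1,2-diol | CC(C)=C1Cc2ccc(OCOC)c(C(OC)OC)c2C1c1cc(C)cc(O)c1O
F6 | step 8 | 2-{(2S)-8-[(1R)-7-(dimethoxymethyl)-6-(methoxymethoxy)-2-(propan-2-ylidene)indan-1-yl]-6-methyl-2,3-dihydro-1,4-benzodioxin-2-yl}propan-2-ol | CC(C)=C1Cc2ccc(OCOC)c(C(OC)OC)c2[C@@H]1c1cc(C)cc2c1O[C@H](C(C)(C)O)CO2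
F0 | step 11 | none | none
F7 | step 5 | rac-2-[7-(dimethoxymethyl)-6-(methoxymethoxy)-1-oxoindan-2-yl]propan-2-yl methanesulfonate | COC(OC)c1c(OCOC)ccc2CC(C(C)(C)OS(C)(=O)=O)C(=O)c12
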